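**Retrosynthetic overview**

- The strategy rests on ring C, the 4-pyranone. Its O1–C8a–C4a–C4 atoms are those of a salicylic acid and its C2–C3 atoms those of an arylacetaldehyde, with C3 (the carbon that carries ring B) as the nucleophile.
- Cutting C3–C4 and O1–C2 gives the O-acetylated benzoyl chloride 11 (ring A with the 6-methoxy and 8-prenyl groups in place) and the morpholine enamine 14 of (3,4-dimethoxyphenyl)acetaldehyde.
- Chloride 11 comes from 4-methoxyresorcinol by formylation, allyl ether Claisen rearrangement to the only free ortho carbon (future C8), acetylation, cross-metathesis to the prenyl group, aldehyde oxidation and neutral chlorination. Direct C-prenylation between the two hydroxyls is avoided as unreliable.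
- Rings A and B are bought. Ring C is the only ring formed, in the last step, where methanolysis of both acetates frees the ortho phenoxide for closure and the 7-hydroxyl of the target at once, so no separate deprotection follows.

Key step: step 9

Remark: enaminones 15 and 16 are drawn E (amino group trans to the ketone); the geometry should not matter, because closure needs only rotation about the C3–C4 single bond.

**Route**

Step 1
Reactants: 1 4-methoxyresorcinol
Product: 3 2,4-dihydroxy-5-methoxybenzaldehyde, via aryl iminium chloride 2 (not isolated)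
Conditions: POCl3, DMF, MeCN, 0 °C → rt; then H2O, 50 °C
Reagents that add atoms: N,N-dimethylformamide CN(C)C=O; water O
Why: Vilsmeier–Haack formylation, in which the chloroiminium ion attacks the carbon para to one hydroxyl and ortho to the other (the carbon between the two hydroxyls is more crowded), and water then hydrolyses iminium salt 2 to the aldehyde.

Step 2
Reactants: 3 2,4-dihydroxy-5-methoxybenzaldehyde; 4 allyl bromide
Product: 5 2-hydroxy-5-methoxy-4-(prop-2-enyloxy)benzaldehyde
Conditions: KHCO3, MeCN, 60 °C (1.05 equiv of 4)
Reagents that add atoms: none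
Why: Williamson etherification in which the 2-hydroxyl, held in a hydrogen bond to the formyl oxygen, is the less acidic and less nucleophilic one, so a weak base and one equivalent of halide should alkylate only the 4-hydroxyl.

Step 3
Reactants: 5 2-hydroxy-5-methoxy-4-(prop-2-enyloxy)benzaldehyde
Product: 6 2,4-dihydroxy-5-methoxy-3-(prop-2-enyl)benzaldehyde
Conditions: N,N-diethylaniline, 190 °C, argon
Reagents that add atoms: none
Why: Aromatic Claisen rearrangement ([3,3]-sigmatropic shift) in which one ortho carbon of the allyl ether carries the methoxy group and cannot rearomatise, so the allyl group should end up only on the carbon between the two oxygens, the future C8.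

Step 4
Reactants: 6 2,4-dihydroxy-5-methoxy-3-(prop-2-enyl)benzaldehyde
Product: 7 2,4-diacetoxy-5-methoxy-3-(prop-2-enyl)benzaldehyde
Conditions: Ac2O, pyridine, DMAP (cat.), CH2Cl2, 0 °C → rt
Reagents that add atoms: acetic anhydride CC(=O)OC(C)=O
Why: DMAP-catalysed O-acetylation of both hindered phenols, which protects them for the metathesis and oxidation and installs the ortho acetate that a stable salicyloyl chloride needs.

Step 5
Reactants: 7 2,4-diacetoxy-5-methoxy-3-(prop-2-enyl)benzaldehyde; 8 2-methyl-2-butene
Product: 9 2,4-diacetoxy-5-methoxy-3-(3-methylbut-2-enyl)benzaldehyde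
Conditions: second-generation Grubbs catalyst (H2IMes)(PCy3)Cl2Ru=CHPh (5 mol %), 8 as co-solvent, CH2Cl2, 40 °C, sealed vessel
Reagents that add atoms: none
Why: Olefin cross-metathesis of a terminal alkene with excess 2-methyl-2-butene, which exchanges the terminal CH2 for an isopropylidene group with release of propene and tolerates the aldehyde and the aryl acetates.

Step 6
Reactants: 9 2,4-diacetoxy-5-methoxy-3-(3-methylbut-2-enyl)benzaldehyde
Product: 10 2,4-diacetoxy-5-methoxy-3-(3-methylbut-2-enyl)benzoic acid
Conditions: NaClO2, NaH2PO4, 2-methyl-2-butene (8, large excess), t-BuOH/H2O, 0 °C → rt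
Reagents that add atoms: sodium chlorite [Na+].[O-]Cl=O
Why: Pinnick oxidation, in which chlorous acid oxidises the aldehyde near pH 4 where aryl acetates survive, and the large excess of scavenger alkene should trap the hypochlorous acid before it adds to the prenyl double bond.

Step 7
Reactants: 10 2,4-diacetoxy-5-methoxy-3-(3-methylbut-2-enyl)benzoic acid
Product: 11 2,4-diacetoxy-5-methoxy-3-(3-methylbut-2-enyl)benzoyl chloride
Conditions: 1-chloro-N,N,2-trimethylprop-1-en-1-amine (1.2 equiv), CH2Cl2, 0 °C → rt; concentrated and used crude
Reagents that add atoms: 1-chloro-N,N,2-trimethylprop-1-en-1-amine CC(C)=C(Cl)N(C)C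
Why: Acid chloride formation with an alpha-chloroenamine through an acyloxyiminium chloride, which runs under neutral conditions without free HCl, so the prenyl double bond is not hydrochlorinated and the acetates stay in place.

Step 8
Reactants: 12 (3,4-dimethoxyphenyl)acetaldehyde; 13 morpholine
Product: 14 (E)-4-[2-(3,4-dimethoxyphenyl)ethenyl]morpholine
Conditions: 4 Å molecular sieves, toluene, 0 °C → rt (1.2 equiv of 13); filtered, concentrated and used at once
Reagents that add atoms: none
Why: Enamine condensation of an enolisable aldehyde with a secondary amine with removal of water, in which conjugation with the aryl ring and the bulk of the amine favour the E isomer.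

Step 9
Reactants: 11 2,4-diacetoxy-5-methoxy-3-(3-methylbut-2-enyl)benzoyl chloride; 14 (E)-4-[2-(3,4-dimethoxyphenyl)ethenyl]morpholine
Product: 17 3-(3,4-dimethoxyphenyl)-7-hydroxy-6-methoxy-8-(3-methylbut-2-enyl)chromen-4-one, via diacetoxy enaminone 15 (not isolated), via dihydroxy enaminone 16 (not isolated)
Conditions: Et3N, CH2Cl2, 0 °C → rt; then K2CO3, MeOH, rt; then AcOH, 40 °C
Reagents that add atoms: none
Why: The beta-carbon of enamine 14 (the aryl-bearing carbon, future C3) attacks the acid chloride to form C3–C4, and triethylamine deprotonates the resulting iminium salt to the vinylogous amide 15, a Stork enamine acylation of the kind known for O-acetylsalicyloyl chlorides. Potassium carbonate in methanol then cleaves both aryl acetates to give 16, whose ortho phenoxide adds to C2, and once acetic acid protonates the amine, morpholine is expelled to form O1–C2 by addition–elimination. Ring C closes in a six-membered 6-endo-trig oxa-Michael mode, the same closure as in the enaminone route from deoxybenzoins to 7-hydroxyisoflavones, and aromatisation of the pyranone together with protonation of morpholine should make it irreversible. No stereocentre is formed. The step needs C-acylation to win over N-acylation and over attack on the aryl acetates: N-acylation of a tertiary enamine is reversible whereas C-acylation is fixed by loss of the C3 proton, and the acid chloride is far more electrophilic than the acetates. The polarity of the enamine places the aryl group at C3 (isoflavone, not flavone), and base followed by weak acid is chosen because hot mineral acid would cyclise the prenyl group onto the free 7-hydroxyl.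

**Compound list**

1 | 4-methoxyresorcinol (4-methoxybenzene-1,3-diol) | COc1ccc(O)cc1O | starting material
2 | N-[(2,4-dihydroxy-5-methoxyphenyl)methylidene]-N-methylmethanaminium chloride | COc1cc(C=[N+](C)C)c(O)cc1O.[Cl-] | intermediate (not isolated)
3 | 2,4-dihydroxy-5-methoxybenzaldehyde | COc1cc(C=O)c(O)cc1O | intermediate
4 | allyl bromide | C=CCBr | starting material
5 | 2-hydroxy-5-methoxy-4-(prop-2-enyloxy)benzaldehyde | C=CCOc1cc(O)c(C=O)cc1OC | intermediate
6 | 2,4-dihydroxy-5-methoxy-3-(prop-2-enyl)benzaldehyde | C=CCc1c(O)c(OC)cc(C=O)c1O | intermediate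
7 | 2,4-diacetoxy-5-methoxy-3-(prop-2-enyl)benzaldehyde | C=CCc1c(OC(C)=O)c(OC)cc(C=O)c1OC(C)=O | intermediate
8 | 2-methyl-2-butene | CC=C(C)C | starting material
9 | 2,4-diacetoxy-5-methoxy-3-(3-methylbut-2-enyl)benzaldehyde | CC(C)=CCc1c(OC(C)=O)c(OC)cc(C=O)c1OC(C)=O | intermediate
10 | 2,4-diacetoxy-5-methoxy-3-(3-methylbut-2-enyl)benzoic acid | CC(C)=CCc1c(OC(C)=O)c(OC)cc(C(=O)O)c1OC(C)=O | intermediate
11 | 2,4-diacetoxy-5-methoxy-3-(3-methylbut-2-enyl)benzoyl chloride | CC(=O)Oc1c(CC=C(C)C)c(OC(C)=O)c(OC)cc1C(=O)Cl | intermediate
12 | (3,4-dimethoxyphenyl)acetaldehyde | COc1ccc(CC=O)cc1OC | starting material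
13 | morpholine | C1COCCN1 | starting material
14 | (E)-4-[2-(3,4-dimethoxyphenyl)ethenyl]morpholine | COc1ccc(/C=C/N2CCOCC2)cc1OC | intermediate
15 | (E)-1-[2,4-diacetoxy-5-methoxy-3-(3-methylbut-2-enyl)phenyl]-2-(3,4-dimethoxyphenyl)-3-(morpholin-4-yl)prop-2-en-1-one | CC(=O)Oc1c(CC=C(C)C)c(OC(C)=O)c(OC)cc1C(=O)/C(c1ccc(OC)c(OC)c1)=C/N1CCOCC1 | intermediate (not isolated)
16 | (E)-1-[2,4-dihydroxy-5-methoxy-3-(3-methylbut-2-enyl)phenyl]-2-(3,4-dimethoxyphenyl)-3-(morpholin-4-yl)prop-2-en-1-one | COc1cc(C(=O)/C(c2ccc(OC)c(OC)c2)=C/N2CCOCC2)c(O)c(CC=C(C)C)c1O | intermediate (not isolated)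
17 | 3-(3,4-dimethoxyphenyl)-7-hydroxy-6-methoxy-8-(3-methylbut-2-enyl)chromen-4-one | COc1ccc(-c2coc3c(CC=C(C)C)c(O)c(OC)cc3c2=O)cc1OC | target

**Step count and risks**

Total step count: 9. Longest linear sequence: 8 (steps 1–7, then step 9).

Steps most likely to fail:

1. Step 9. N-acylation or acetyl transfer to the enamine may outrun C-acylation at the ortho-substituted acid chloride, or closure may stall at the open enaminone. The fallback sets out from acid chloride 11 and returns at target 17.
   - Commercial 3,4-dimethoxybenzyl chloride is converted with zinc dust and LiCl in THF into (3,4-dimethoxybenzyl)zinc chloride F1.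
   - Negishi acylation of 11 with F1 under Pd(PPh3)4 catalysis in THF at rt should give 1-[2,4-diacetoxy-5-methoxy-3-(3-methylbut-2-enyl)phenyl]-2-(3,4-dimethoxyphenyl)ethanone F2.
   - K2CO3 in MeOH should remove both acetates to give 1-[2,4-dihydroxy-5-methoxy-3-(3-methylbut-2-enyl)phenyl]-2-(3,4-dimethoxyphenyl)ethanone F3.
   - N,N-dimethylformamide dimethyl acetal in THF at 60 °C should condense at the methylene to give (E)-1-[2,4-dihydroxy-5-methoxy-3-(3-methylbut-2-enyl)phenyl]-3-(dimethylamino)-2-(3,4-dimethoxyphenyl)prop-2-en-1-one F4, which closes with loss of dimethylamine to 17.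
   - This is the known deoxybenzoin route; C2 enters as a one-carbon electrophile instead of with the enamine.

2. Step 8. Self-aldol condensation of the enolisable arylacetaldehyde may compete with enamine formation, and the enamine may hydrolyse on handling. The fallback sets out from morpholine 13 and returns at enamine 14.
   - Commercial (E)-3,4-dimethoxycinnamic acid undergoes catalytic Hunsdiecker bromodecarboxylation (N-bromosuccinimide, LiOAc cat., MeCN/H2O, rt) to (E)-4-(2-bromoethenyl)-1,2-dimethoxybenzene F5.
   - Palladium-catalysed amination of this alkenyl bromide with 13 (Pd2(dba)3, BINAP, NaOtBu, toluene, 80 °C) should give 14 with retention of the E geometry and without any free aldehyde.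

3. Step 6. Hypochlorous acid may add to the electron-rich trisubstituted prenyl double bond despite the scavenger. The fallback sets out from allyl aldehyde 7 and returns at acid 10.
   - The Pinnick oxidation is run before the metathesis, on the less nucleophilic terminal alkene, to give 2,4-diacetoxy-5-methoxy-3-(prop-2-enyl)benzoic acid F6.
   - Cross-metathesis of F6 with 8 (second-generation Grubbs catalyst, CH2Cl2, 40 °C), which tolerates a free carboxylic acid, then installs the prenyl group.

**Further compounds**

F1 | step 9 | (3,4-dimethoxybenzyl)zinc chloride | COc1ccc(C[Zn]Cl)cc1OC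
F2 | step 9 | 1-[2,4-diacetoxy-5-methoxy-3-(3-methylbut-2-enyl)phenyl]-2-(3,4-dimethoxyphenyl)ethanone | CC(=O)Oc1c(CC=C(C)C)c(OC(C)=O)c(OC)cc1C(=O)Cc1ccc(OC)c(OC)c1
F3 | step 9 | 1-[2,4-dihydroxy-5-methoxy-3-(3-methylbut-2-enyl)phenyl]-2-(3,4-dimethoxyphenyl)ethanone | COc1ccc(CC(=O)c2cc(OC)c(O)c(CC=C(C)C)c2O)cc1OC
F4 | step 9 | (E)-1-[2,4-dihydroxy-5-methoxy-3-(3-methylbut-2-enyl)phenyl]-3-(dimethylamino)-2-(3,4-dimethoxyphenyl)prop-2-en-1-one | CN(C)/C=C(/C(=O)c1cc(OC)c(O)c(CC=C(C)C)c1O)c1ccc(OC)c(OC)c1
F5 | step 8 | (E)-4-(2-bromoethenyl)-1,2-dimethoxybenzene | COc1ccc(/C=C/Br)cc1OC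
F6 | step 6 | 2,4-diacetoxy-5-methoxy-3-(prop-2-enyl)benzoic acid | C=CCc1c(OC(C)=O)c(OC)cc(C(=O)O)c1OC(C)=O
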